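Its constants are assumed.

Time came first at the meeting on this flask: the run lasts 12 min, and the partner's half-life by its own decay is 4.33 s, far shorter than the run. The meeting therefore asked who gets the partner during its feed.

solid substrate 2.0 mM; partner 2.40 mM (fed, over 15 s); initiator 0.20 mM; time 12 min

    starting material + initiating radical → chain carrier (k1 = 2.0 × 10⁵ /M/s)
    partner + chain carrier → target + initiating radical (k2 = 3.7 × 10⁵ /M/s)
    2 chain carrier → ended chains A (k3 = 2 × 10⁷ /M/s)
    partner → decomposed reagent (k4 = 0.16 /s)
    solid substrate ⇌ starting material, rate k5*(cs5 - [starting material]) while solid is left; crystals form when [starting material] > cs5 (cs5 = 0.95 mM, k5 = 0.56 /s)
    2 initiating radical → ended chains B (k6 = 3 × 10⁶ /M/s)
    initiator → 2 initiating radical (k7 = 0.024 /s)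

- percent here means solid substrate units held: one ended chains A counts as two
- where a step has two of a species, its rate is k times that concentration squared, and two are used at each turn
- solid substrate is a solid; its amount is given per volume of the solution
- at the start none of the solid substrate is in solution
- what has only dissolved of solid substrate counts as not reacted
- starting material means what is dissolved; the solid is not counted in it
- the reaction counts as stopped when no species that holds the solid substrate changes by six tenths of a point or more over the second half of the time
- run time (flask): 12 min

* why nothing more happens at 12 min, or that something still does (for what has run out or reacted, a solid counts together with what of it has only dissolved) (it is still moving / forward and back rates have come level / all of the solid substrate has reacted / the partner has run out first)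
* part of the solid substrate that has turned into other species by 12 min (what has only dissolved does not count)
* the target standing at 12 min, as a percentage of the solid substrate charged
* the starting material standing at 12 min, as a percentage of the solid substrate charged

The secretary argued, as her own reckoning, that the partner has two exits: the chain step with chain carrier, and decay. Both rates carry the partner's concentration, so it cancels from their ratio at every instant, and the ratio is the chain rate constant times the chain carrier over the decay constant. The two exits stand level at a chain carrier of 4.32 × 10⁻⁴ mM.

She then took the radicals made by the initiator to be lost two at a time by the chain carrier's termination. This puts the chain carrier at the square root of the initiator's decay constant times its concentration over the termination constant, which is 4.90 × 10⁻⁴ mM at the charge, more than the level value. The ratio there is 1.13.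

The initiator falls exponentially, so in her reckoning the chain carrier falls at the exponential of minus 0.5 times the initiator's decay constant times time. She evaluated this at the partner's mean moment of use, the middle of the feed plus one lifetime against both exits, 10.4 s. That gave 1.00, which she carried as the partner split, target formed per decomposed reagent formed. Her target is then the partner charge times the split over one plus the split, 1.20 mM, or 60.0% of the solid substrate charged. Her reckoning went no further than the target.

The forecast gave the partner has run out first, with conversion 77%, target 58% and starting material 23%, on the ground that “The partner is lost to chain reaction and to its own decay at about equal rates”. Its target stood slightly below the secretary's.

The simulation gives the partner has run out first, with conversion 76.4%, target 57.5% and starting material 23.6%.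

The partner's decay is the main reason this flask's target stands at 57.5% with the partner at 0%: with that step struck out, the target reaches 95.3%. The split read from this flask at 12.0 min is 0.920, against the reckoned 1.00. The partner's charge stands nowhere in the reckoned split, so the neighbour flask with 1.4 mM of partner should form 0.700 mM of target; that neighbour's target stands at 34.4% of the solid substrate charged, 0.689 mM.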